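# Proposed total synthesis of CNP0439949.2 (compound 41)

## Analysis of the target

Target 41 consists of two decalins joined by a C11–C12 ethylene bridge between two quaternary carbons, C5 of the left bicycle and C9′ of the right one, with a hydroquinone bis(hydrogen sulfate) on the methylene attached to C9. The numbering used throughout is C1–C10 for the left decalin (ring A: C1–C5 and C10; ring B: C5–C10), C11 (on C5) and C12 (on C9′) for the bridge, and C1′–C10′ for the right decalin (ring A′: C1′–C5′ and C10′; ring B′: C5′–C10′); β means the face of C10–H on the left and the face of the C8′ and C9′ methyl groups on the right. The left decalin is cis-fused: C11 on C5, the hydrogen on C10, the benzyl group on C9 and the methyl on C8 are all β, only the C9 methyl is α, and C4 carries an exocyclic methylene. The right decalin has a C1′=C10′ double bond, an α hydrogen on C5′, cis (β) methyl groups on C8′ and C9′, and C12 α on C9′. The four stereocentres on the left and the three on the right are insulated from each other by the bridge, so each half has to be made as a single enantiomer of defined absolute configuration. Sensitive groups are the aryl sulfate monoesters (introduced last), the 1,1-disubstituted and trisubstituted alkenes (acid-labile, and they rule out late hydrogenation) and the electron-rich hydroquinone. The hard points are the quaternary C9 next to C8 and 1,3 to the quaternary C5, the bond between two neopentyl positions (C11–C12), and the placing of the right-hand double bond at C1′=C10′ and not at the tetrasubstituted C5′=C10′ position. The strategy rests on ring B of the left half: a quaternary C5 bearing C11 and a cis C10–H are what suprafacial addition of a four-carbon diene across the C5=C10 double bond of a ring A enone delivers, provided that the enone carries the future C11 as an ester.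

## Retrosynthetic reasoning

**Sulfate and phenol unmasking (41 ⇒ 40 ⇒ 38).** The two O–S bonds are cut first, because the sulfate monoesters tolerate none of the earlier chemistry. The hydroquinone 40 is traced to its dimethyl ether 38, so that the arene travels through the route as an inert, commercially available benzyl unit.

**C4 methylene (38 ⇒ 37 ⇒ 36 ⇒ 35).** The exocyclic C=C bond is cut to the C4 ketone 37. It is placed late because a 1,1-disubstituted alkene would not survive the hydrogenation that sets C8, nor a radical at C11. Before that the C4 oxygen is carried as the silyl ether 35, which also removes the only competing enolisable carbonyl from the enolate chemistry at C9.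

**Bridge (35 ⇒ 34 ⇒ 17 + 31).** The C11–C12 bond is cut. This divides the molecule into two halves of similar size, each with its own stereocentres, and it lets the ester carbon of the cycloadduct become C11. Forward, the C12 organolithium 32, made from iodide 31, must add to the non-enolisable neopentyl aldehyde 17, and the resulting C11 oxygen must be removed by radical deoxygenation via xanthate 34. A polar union is preferred over alkylation because neither neopentyl carbon can act as an SN2 electrophile.

**C8 methyl (17 ⇒ 16 ⇒ 15 ⇒ 14 ⇒ 13).** The aldehyde 17 comes from the ester 15 by reduction to 16 and re-oxidation. The C8–CH3 group is traced to the C8 ketone of 13 by methylenation (14) and hydrogenation. The forward hydrogenation has to deliver hydrogen to the α face of C8, anti to the benzyl group.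

**C9 benzyl (13 ⇒ 10 + 11).** The C9–CH2Ar bond is cut. Enone 10 has a single acidic position (C9–H, α′ to the C8 ketone; C5 is quaternary), so its cross-conjugated enolate 12 forms without regiochemical ambiguity. Alkylation with bromide 11 on the convex face of the cis-decalin puts the benzyl group on the face of C10–H. The C9 configuration of the cycloadduct is therefore irrelevant.

**Enone and C4 masking (10 ⇒ 9 ⇒ 8 ⇒ 7).** The C6=C7 bond of 10 is derived from the silyl enol ether of 7 by dehydrogenation, after the C4 ketone has been reduced (8) and silylated (9).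

**Key disconnection (7 ⇒ 4 + 6).** Ring B is opened at C5–C6 and C9–C10. No other cut makes the quaternary C5, the cis fusion and a differentiated C8 oxygen in one operation from two achiral partners, each one step from a commercial compound. Forward, the β-keto ester dienophile 4 and the 2-silyloxydiene 6 must combine with regiocontrol (C9 to C10), on one face of 4 (catalyst control), and without loss of the silyl enol ether. Compounds 4 and 6 come from 1 and 5.

**Right half, quaternary C9′ (31 ⇒ 30 ⇒ 28).** The C9′–C12 bond is cut in the sense of a [2,3]-sigmatropic shift from an oxygen on C1′. This one event makes the quaternary centre, transfers the C1′ configuration to C9′ (C12 arrives on the face of the C–O bond, anti to the C8′ methyl) and leaves the double bond at C1′=C10′, which a cationic methyl-shift approach would not do reliably.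

**Right half, bicycle (28 ⇒ 27 ⇒ 26).** Both rings are opened at C5′–C10′ and C8′–C9′ to the acyclic dienyne 26. An E,E diene and an alkyne can only give the cis relation of H5′ and H8′, and the propargylic ether stereocentre controls the face.

**Right half, chain (26 ⇒ 25 ⇒ 24 ⇒ 23 ⇒ 21 ⇒ 18 + 19).** The single stereocentre of 25 comes from asymmetric reduction of ynone 24. The chain is assembled from ester 23 and, before it, from aldehyde ester 21 (the Michael adduct of 18 and 19, which holds the gem-dimethyl carbon).

## Alternatives that were turned down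

Alternative 1: photocycloaddition to build the quaternary carbon of ring B′. Disconnection: C9′–C12 and the bond from C10′ to the central carbon of propa-1,2-diene A3. Forward, the bicyclic enone A2 would be irradiated with A3 to give the methylenecyclobutane A1.

- For it: enone–allene [2+2] reactions are dependable for forming a congested bond at the β-carbon, the head-to-head regiochemistry is predictable, and the incoming group should add anti to the C8′ methyl. On the single task of making the C9′ quaternary centre intermolecularly it is at least as strong as the [2,3] shift used here.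
- Against it: A1 is several steps away from anything that can be joined. The cyclobutane has to be cleaved (oxidative cleavage, then retro-Claisen opening), which leaves two carbons on C9′, so that C11 would come from the right half and the union would have to form the quaternary C5. The C1′ ketone with C10′–H then has to be turned into the C1′=C10′ alkene against enolisation towards C2′. A2 itself needs its C5′/C8′ relation set first, and the left half remains unsolved.
- Comparison: the chosen plan solves the quaternary C5, the cis fusion and ring B in one catalytic step, and gets the C9′ centre and the alkene position together from one sigmatropic event.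

Alternative 2: double methylation of a benzyl enone. Disconnection: C8–CH3 and C9–CH3. Forward, conjugate addition of Al(CH3)3 to 2-(2,5-dimethoxybenzyl)cyclohex-2-en-1-one A5, catalysed by Cu(OTf)2 and a chiral phosphoramidite, followed by C-methylation of the enolate with CH3I trans to the new C8 methyl, would give ketone A4.

- For it: it is short, catalytic and enantioselective, and on the C8/C9 pair it is clearly stronger than the chosen route, which has to set C8 by a face-selective hydrogenation.
- Against it: A4 is monocyclic. Ring A, the quaternary C5 with its one-carbon branch and the cis C10–H would all have to be built by annulation onto the C10 ketone, next to the quaternary C9. That means three further C–C bonds and two stereocentres with no obvious control element, and C10 has to pass from a carbonyl to a CH.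
- Comparison: the chosen strategy gives up the easy C8/C9 control but obtains C5, C10 and ring B together, which are harder to reach.

Alternative 3: benzannulation to grow the hydroquinone. Disconnection: the arene ring. Forward, the C9-propargyl compound A8 would react with the Fischer carbene complex (CO)5Cr=C(OCH3)CH=CH2 A7 to give the hydroquinone monomethyl ether A6.

- For it: the arene is made late, the regiochemistry (larger alkyne substituent ortho to the phenol) is reliable, and the two oxygens come out differentiated, which would be an advantage if the two sulfates had to be told apart.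
- Against it: it spends a stoichiometric amount of A7 on the most advanced intermediate A8, whose two alkenes can interfere, it still needs a demethylation of A6, and it addresses none of the seven stereocentres or the bridge.
- Comparison: on stereochemistry it is neutral. The chosen route introduces the complete arene in one alkylation with commercial bromide 11, so it is shorter by several steps; what is lost is flexibility for arene analogues.

Key step: step 3

## Assumptions

- The (S,S)-configured bis(oxazoline) in step 3 and RuCl[(S,S)-TsDPEN](p-cymene) in step 15 are taken to give the configurations drawn; if the sense of induction proves opposite, the mirror-image ligand is used.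
- The C4 carbinol (steps 4–23) is drawn as the α-alcohol and C11 in 33 and 34 as an epimer mixture; both centres are removed later and their configuration does not matter.

## Route

Step 1
Reactants: 1 methyl 2-oxocyclohexane-1-carboxylate
Product: 4 methyl 6-oxocyclohex-1-ene-1-carboxylate, via selenide 2 (not isolated), via selenoxide 3 (not isolated)
Conditions: PhSeCl, pyridine, CH2Cl2, 0 °C; then H2O2 (30 % aq), 0 → 25 °C
Reagents that add atoms: none
Why: α-Selenenylation of the β-keto ester and selenoxide syn-elimination (Reich–Sharpless dehydrogenation) can only eliminate into the ring; 4 is used at once because it dimerises on standing.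

Step 2
Reactants: 5 pent-1-en-3-one
Product: 6 (Z)-3-(tert-butyldimethylsilyloxy)penta-1,3-diene
Conditions: TBSOTf, Et3N, CH2Cl2, 0 °C
Reagents that add atoms: tert-butyldimethylsilyl trifluoromethanesulfonate CC(C)(C)[Si](C)(C)OS(=O)(=O)C(F)(F)F
Why: Soft enolisation and O-silylation (silyl dienol ether formation) on the ethyl side, the only enolisable position; amine/silyl triflate conditions give mainly the Z enol ether.

Step 3
Reactants: 4 methyl 6-oxocyclohex-1-ene-1-carboxylate; 6 (Z)-3-(tert-butyldimethylsilyloxy)penta-1,3-diene
Product: 7 methyl (4aR,8S,8aR)-7-(tert-butyldimethylsilyloxy)-8-methyl-4-oxo-1,3,4,5,8,8a-hexahydronaphthalene-4a(2H)-carboxylate (cis-fused adduct: C4 ketone; C5 ester; C7=C8 silyl enol ether)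
Conditions: Cu(OTf)2 (10 mol %), (S,S)-t-Bu-BOX (11 mol %), 4 Å MS, CH2Cl2, −78 → −40 °C, slow addition of 4
Reagents that add atoms: none
Why: The β-keto ester 4 chelates divalent copper through both carbonyl oxygens, which lowers the LUMO of the C5=C10 bond and holds it inside the chiral pocket of the bis(oxazoline); diene 6 then adds in a concerted but asynchronous [4+2] cycloaddition in which the nucleophilic terminus C9 bonds to the enone β-carbon C10 ahead of the C6–C5 bond. The closest known reaction type is the Lewis-acid-promoted Diels–Alder reaction of 2-alkoxycarbonylcycloalk-2-enones with 2-silyloxydienes, together with enantioselective Cu(OTf)2–bis(oxazoline) catalysis of two-point-binding dienophiles. Ring B (C5–C6–C7–C8–C9–C10) is closed in a six-membered suprafacial–suprafacial mode, two σ bonds in one step, and the new C7=C8 bond remains as a silyl enol ether. C5 and C10 become cis because both bonds form on one face of the ring A alkene, and their absolute configuration is set by the ligand, which shields one face of the chelated dienophile. C9 follows from the Z geometry of 6 and a ring-endo transition state, and it is of no consequence because it is re-made in step 7. The step needs regioselectivity, which the silyloxy donor on C8 secures, face selectivity, which the ligand secures, and chemoselectivity over Mukaiyama–Michael desilylation and over dimerisation of 4, for which low temperature, sieves and slow addition are used.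

Step 4
Reactants: 7 cis-fused adduct (C4 ketone)
Product: 8 methyl 4α-hydroxy analogue of 7 (C4–OH trans to the C5 ester; silyl enol ether intact)
Conditions: NaBH4, MeOH/THF, −20 °C
Reagents that add atoms: none
Why: Chemoselective borohydride reduction of the ketone (ester and silyl enol ether are inert); hydride is expected from the convex β face; the step removes the only other enolisable carbonyl before the C9 enolate chemistry.

Step 5
Reactants: 8 4α-alcohol
Product: 9 4α-(tert-butyldimethylsilyl) ether of 8
Conditions: TBSOTf, 2,6-lutidine, CH2Cl2, 0 °C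
Reagents that add atoms: tert-butyldimethylsilyl trifluoromethanesulfonate CC(C)(C)[Si](C)(C)OS(=O)(=O)C(F)(F)F
Why: Silyl ether formation by the triflate/lutidine protocol suited to a hindered secondary alcohol; the silyl enol ether is stable under these non-acidic conditions.

Step 6
Reactants: 9 bis-silyl compound
Product: 10 enone (C4α-OTBS; C5β-CO2CH3; C6=C7; C8 ketone; C9–CH3; C10β-H)
Conditions: Pd(OAc)2 (1.05 equiv), MeCN, 25 °C
Reagents that add atoms: none
Why: Saegusa–Ito oxidation: palladation at C7 and β-hydride elimination of H6 give the C6=C7 enone; C9–H is then the only acidic hydrogen (C5 is quaternary), which makes step 7 regiospecific.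

Step 7
Reactants: 10 enone; 11 2-(bromomethyl)-1,4-dimethoxybenzene
Product: 13 C9-quaternary enone (C9 α-CH3 and β-(2,5-dimethoxybenzyl); otherwise as 10), via lithium dienolate 12 (not isolated)
Conditions: LiN(i-Pr)2, THF, −78 °C; then 11, DMPU, −78 → 0 °C
Reagents that add atoms: none
Why: Kinetic α′-deprotonation gives the cross-conjugated dienolate 12, which is C-alkylated at C9 by the benzylic bromide (enolate alkylation); attack comes from the convex β face, anti to the pseudoaxial C10–C1 bond of ring A, so the benzyl group ends on the face of C10–H and the methyl ends α.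

Step 8
Reactants: 13 C9-quaternary enone
Product: 14 diene (C8=CH2 and C6=C7; otherwise as 13)
Conditions: Ph3PCH3Br, KOt-Bu, toluene, 80 °C
Reagents that add atoms: methyltriphenylphosphonium bromide C[P+](c1ccccc1)(c1ccccc1)c1ccccc1.[Br-]
Why: Wittig methylenation of the hindered ketone with excess salt-free ylide at elevated temperature; the neopentyl methyl ester does not react.

Step 9
Reactants: 14 diene
Product: 15 saturated ester (C8 β-CH3 and α-H; C6 and C7 saturated)
Conditions: H2 (1 atm), Pd/C (10 %), EtOAc, 25 °C
Reagents that add atoms: none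
Why: Catalytic hydrogenation of both C=C bonds; once the C7=C8(CH3) alkene is formed, A(1,2) strain with the C8 methyl keeps the larger C9 substituent (benzyl) pseudoaxial, so hydrogen is delivered to C8 from the opposite, α face and the methyl ends β, cis to the benzyl group.

Step 10
Reactants: 15 saturated ester
Product: 16 C11 primary alcohol (C5β-CH2OH)
Conditions: LiAlH4, THF, 0 → 65 °C
Reagents that add atoms: none
Why: Hydride reduction of the neopentyl ester; silyl and aryl ethers are inert.

Step 11
Reactants: 16 C11 alcohol
Product: 17 C11 aldehyde (C5β-CHO)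
Conditions: Dess–Martin periodinane, CH2Cl2, 25 °C
Reagents that add atoms: none
Why: Dess–Martin oxidation to an aldehyde that cannot enolise or epimerise because C5 is quaternary.

Step 12
Reactants: 18 2-methylpropanal; 19 methyl prop-2-enoate
Product: 21 methyl 4,4-dimethyl-5-oxopentanoate, via enamine 20 (not isolated)
Conditions: pyrrolidine, benzene, reflux (−H2O); then 19, MeCN, reflux; then AcOH/H2O
Reagents that add atoms: none
Why: Stork enamine Michael addition; hydrolysis returns the aldehyde with the gem-dimethyl quaternary carbon (future C4′) in place.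

Step 13
Reactants: 21 methyl 4,4-dimethyl-5-oxopentanoate
Product: 23 methyl (5E,7E)-4,4-dimethylnona-5,7-dienoate, via 5Z isomer 22 (not isolated)
Conditions: [(E)-but-2-enyl]PPh3Cl, n-BuLi, THF, −78 → 25 °C; then I2 (5 mol %), hexane, daylight, 25 °C
Reagents that add atoms: (E)-but-2-en-1-yltriphenylphosphonium chloride C/C=C/C[P+](c1ccccc1)(c1ccccc1)c1ccccc1.[Cl-]
Why: Wittig olefination with a semi-stabilised allylic ylide gives a 5E/5Z mixture, and iodine-catalysed equilibration moves it to the E,E diene because a Z alkene next to the quaternary carbon is strongly strained; residual Z isomer cannot reach the s-cis geometry and is left behind in step 17.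

Step 14
Reactants: 23 methyl (5E,7E)-4,4-dimethylnona-5,7-dienoate
Product: 24 (8E,10E)-7,7-dimethyldodeca-8,10-dien-2-yn-4-one
Conditions: 1-propynyllithium, BF3·OEt2, THF, −78 °C; then H2O
Reagents that add atoms: 1-propynyllithium [Li]C#CC
Why: Acylation of a lithium acetylide by an ester in the presence of BF3 (alkynyl ketone synthesis); the boron-complexed tetrahedral intermediate persists until work-up, which prevents a second addition.

Step 15
Reactants: 24 ynone
Product: 25 (4S,8E,10E)-7,7-dimethyldodeca-8,10-dien-2-yn-4-ol
Conditions: RuCl[(S,S)-TsDPEN](p-cymene) (1 mol %), i-PrOH, 25 °C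
Reagents that add atoms: none
Why: Noyori asymmetric transfer hydrogenation of an alkynyl ketone; the alkyne is the π-substituent recognised by the catalyst, hydride goes to one carbonyl face and sets the future C1′; the diene is not reduced.

Step 16
Reactants: 25 (S)-propargylic alcohol
Product: 26 tributylstannylmethyl ether of 25
Conditions: KH, THF, 0 °C; then Bu3SnCH2I, 25 °C
Reagents that add atoms: tributyl(iodomethyl)stannane CCCC[Sn](CCCC)(CCCC)CI
Why: Williamson O-alkylation of the potassium alkoxide; the ether is the precursor of the later Wittig–Still rearrangement and a bulky, non-coordinating group for stereocontrol in step 17.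

Step 17
Reactants: 26 acyclic dienyne ether
Product: 27 bicyclic stannylmethyl ether (1′α-OCH2SnBu3; C9′=C10′ bearing the C9′ methyl; C6′=C7′; 5′α-H; 8′β-CH3; 4′,4′-dimethyl)
Conditions: Ni(cod)2 (10 mol %), P(O-2-biphenylyl)3 (30 mol %), THF, 40 °C
Reagents that add atoms: none
Why: Zerovalent-nickel-catalysed intramolecular [4+2] cycloaddition of an unactivated dienyne, a reaction type that runs near room temperature where the thermal version needs more than 150 °C; the E,E diene geometry is transferred to the cis relation of H5′ and H8′, and developing A(1,3) strain with the C9′ methyl keeps the C1′ oxygen axial on the chair-like ring A′, that is cis to the axial H5′.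

Step 18
Reactants: 27 bicyclic 1,4-diene
Product: 28 6′,7′-dihydro compound (only C9′=C10′ left)
Conditions: 2-nitrobenzenesulfonylhydrazide, Et3N, CH2Cl2, 25 °C
Reagents that add atoms: none
Why: Diimide reduction is selective for the cis-disubstituted C6′=C7′ bond, the tetrasubstituted C9′=C10′ bond is inert, and the oxidation-prone 1,4-diene is removed.

Step 19
Reactants: 28 allylic stannylmethyl ether
Product: 30 [(1R,2S,4aS)-1,2,5,5-tetramethyl-1,2,3,4,4a,5,6,7-octahydronaphthalen-1-yl]methanol (right half with C12–OH), via alkoxymethyllithium 29 (not isolated)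
Conditions: n-BuLi, THF, −78 → −20 °C; then H2O
Reagents that add atoms: none
Why: Tin–lithium exchange gives the α-alkoxy carbanion 29, which undergoes the Wittig–Still [2,3]-sigmatropic rearrangement: C12 is delivered to C9′ on the face of the axial C1′–O bond (α, anti to the C8′ methyl) and the double bond moves to C1′=C10′, so the quaternary centre and the alkene position are set in one stereospecific event.

Step 20
Reactants: 30 neopentyl alcohol
Product: 31 (1R,2S,4aS)-1-(iodomethyl)-1,2,5,5-tetramethyl-1,2,3,4,4a,5,6,7-octahydronaphthalene
Conditions: I2, PPh3, imidazole, toluene, 80 °C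
Reagents that add atoms: iodine II
Why: Appel-type iodination of a neopentyl alcohol at elevated temperature; the substitution is SN2, so no cation is formed next to the homoallylic alkene.

Step 21
Reactants: 31 iodide; 17 C11 aldehyde
Product: 34 S-methyl xanthate of the coupled C11 carbinol (C11 bears OC(=S)SCH3; C11–C12 bond formed; C4α-OTBS), via organolithium 32 (not isolated), via lithium alkoxide 33 (not isolated)
Conditions: 31, t-BuLi (2.1 equiv), Et2O/pentane, −78 °C; then 17, −78 → 0 °C; then CS2, THF, 0 °C; then MeI, 25 °C
Reagents that add atoms: carbon disulfide S=C=S; iodomethane CI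
Why: Lithium–iodine exchange gives the neopentyl organolithium 32, which adds 1,2 to the non-enolisable aldehyde; the alkoxide 33 is trapped in the same flask as the xanthate (both C11 epimers are carried on).

Step 22
Reactants: 34 xanthate
Product: 35 coupled silyl ether (C11 and C12 both CH2; C4α-OTBS; dimethoxyarene)
Conditions: Bu3SnH, AIBN (cat.), benzene, 80 °C
Reagents that add atoms: none
Why: Barton–McCombie deoxygenation; the secondary C11 radical has no β-leaving group, C4 is still sp3, and the C1′=C10′ bond could only be reached by a slow 4-exo or 5-endo closure, so the radical is simply reduced.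

Step 23
Reactants: 35 coupled silyl ether
Product: 36 C4α alcohol
Conditions: Bu4NF, THF, 60 °C
Reagents that add atoms: none
Why: Fluoride cleavage of the hindered secondary silyl ether; no acid is present, so the trisubstituted alkene is not at risk.

Step 24
Reactants: 36 C4 alcohol
Product: 37 C4 ketone
Conditions: Dess–Martin periodinane, CH2Cl2, 25 °C
Reagents that add atoms: none
Why: Dess–Martin oxidation of a secondary alcohol; the alkene and the electron-rich arene are untouched.

Step 25
Reactants: 37 C4 ketone
Product: 38 4-methylidene compound (dimethyl ether of the hydroquinone)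
Conditions: Ph3PCH3Br, KOt-Bu, toluene, 90 °C
Reagents that add atoms: methyltriphenylphosphonium bromide C[P+](c1ccccc1)(c1ccccc1)c1ccccc1.[Br-]
Why: Wittig methylenation of the ketone next to the quaternary C5; the alkene is introduced only now because it would not have survived steps 9 and 22.

Step 26
Reactants: 38 dimethyl ether
Product: 40 hydroquinone, via benzoquinone 39 (not isolated)
Conditions: (NH4)2Ce(NO3)6, MeCN/H2O, 0 °C; then aq Na2S2O4, Et2O, 25 °C
Reagents that add atoms: water O
Why: Oxidative demethylation of a 1,4-dimethoxyarene by tetravalent cerium gives the quinone (its oxygens come from water), and dithionite reduces it in the work-up; the arene is oxidised in preference to either alkene.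

Step 27
Reactants: 40 hydroquinone
Product: 41 CNP0439949.2 (bis(hydrogen sulfate))
Conditions: SO3·pyridine, pyridine, 25 °C; then cation-exchange resin (H+ form), MeOH/H2O, 0 °C
Reagents that add atoms: sulfur trioxide pyridine complex O=S(=O)([O-])[n+]1ccccc1
Why: O-Sulfation of both phenols with the sulfur trioxide–pyridine complex; cold cation exchange gives the free bis(hydrogen sulfate), which is best stored as its disodium salt.

## Compound list

1 | methyl 2-oxocyclohexane-1-carboxylate | COC(=O)C1CCCCC1=O | starting material
2 | methyl 2-oxo-1-(phenylselanyl)cyclohexane-1-carboxylate | COC(=O)C1([Se]c2ccccc2)CCCCC1=O | intermediate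
3 | methyl 2-oxo-1-(phenylseleninyl)cyclohexane-1-carboxylate | COC(=O)C1([Se](=O)c2ccccc2)CCCCC1=O | intermediate
4 | methyl 6-oxocyclohex-1-ene-1-carboxylate | COC(=O)C1=CCCCC1=O | intermediate
5 | pent-1-en-3-one | CCC(=O)C=C | starting material
6 | (Z)-3-(tert-butyldimethylsilyloxy)penta-1,3-diene | C=C/C(O[Si](C)(C)C(C)(C)C)=C/C | intermediate
7 | methyl (4aR,8S,8aR)-7-(tert-butyldimethylsilyloxy)-8-methyl-4-oxo-1,3,4,5,8,8a-hexahydronaphthalene-4a(2H)-carboxylate | O=C1CCC[C@H]2[C@]1(C(=O)OC)CC=C(O[Si](C)(C)C(C)(C)C)[C@H]2C | intermediate
8 | 4α-alcohol of 7 | O[C@@H]1CCC[C@H]2[C@]1(C(=O)OC)CC=C(O[Si](C)(C)C(C)(C)C)[C@H]2C | intermediate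
9 | 4α-silyl ether of 8 | CC(C)(C)[Si](C)(C)O[C@@H]1CCC[C@H]2[C@]1(C(=O)OC)CC=C(O[Si](C)(C)C(C)(C)C)[C@H]2C | intermediate
10 | 6-en-8-one with 4α-OTBS and 5β-ester | CC(C)(C)[Si](C)(C)O[C@@H]1CCC[C@H]2[C@]1(C(=O)OC)C=CC(=O)[C@H]2C | intermediate
11 | 2-(bromomethyl)-1,4-dimethoxybenzene | COc1ccc(OC)c(CBr)c1 | starting material
12 | lithium C8(O)=C9 dienolate of 10 | CC(C)(C)[Si](C)(C)O[C@@H]1CCC[C@H]2[C@]1(C(=O)OC)C=CC(O[Li])=C2C | intermediate
13 | C9-quaternary enone (9α-methyl, 9β-(2,5-dimethoxybenzyl)) | CC(C)(C)[Si](C)(C)O[C@@H]1CCC[C@H]2[C@]1(C(=O)OC)C=CC(=O)[C@]2(C)Cc1cc(OC)ccc1OC | intermediate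
14 | 8-methylidene-6-ene | CC(C)(C)[Si](C)(C)O[C@@H]1CCC[C@H]2[C@]1(C(=O)OC)C=CC(=C)[C@]2(C)Cc1cc(OC)ccc1OC | intermediate
15 | saturated ester with 8β-methyl | CC(C)(C)[Si](C)(C)O[C@@H]1CCC[C@H]2[C@]1(C(=O)OC)CC[C@H](C)[C@]2(C)Cc1cc(OC)ccc1OC | intermediate
16 | C11 alcohol | CC(C)(C)[Si](C)(C)O[C@@H]1CCC[C@H]2[C@]1(CO)CC[C@H](C)[C@]2(C)Cc1cc(OC)ccc1OC | intermediate
17 | C11 aldehyde | CC(C)(C)[Si](C)(C)O[C@@H]1CCC[C@H]2[C@]1(C=O)CC[C@H](C)[C@]2(C)Cc1cc(OC)ccc1OC | intermediate
18 | 2-methylpropanal | CC(C)C=O | starting material
19 | methyl prop-2-enoate | C=CC(=O)OC | starting material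
20 | 1-(2-methylprop-1-en-1-yl)pyrrolidine | CC(C)=CN1CCCC1 | intermediate
21 | methyl 4,4-dimethyl-5-oxopentanoate | COC(=O)CCC(C)(C)C=O | intermediate
22 | methyl (5Z,7E)-4,4-dimethylnona-5,7-dienoate | COC(=O)CCC(C)(C)/C=C\C=C\C | intermediate
23 | methyl (5E,7E)-4,4-dimethylnona-5,7-dienoate | COC(=O)CCC(C)(C)/C=C/C=C/C | intermediate
24 | (8E,10E)-7,7-dimethyldodeca-8,10-dien-2-yn-4-one | CC#CC(=O)CCC(C)(C)/C=C/C=C/C | intermediate
25 | (4S,8E,10E)-7,7-dimethyldodeca-8,10-dien-2-yn-4-ol | CC#C[C@@H](O)CCC(C)(C)/C=C/C=C/C | intermediate
26 | tributylstannylmethyl ether of 25 | CC#C[C@@H](OC[Sn](CCCC)(CCCC)CCCC)CCC(C)(C)/C=C/C=C/C | intermediate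
27 | bicyclic stannylmethyl ether (1′α-O, 6′-ene, 9′(10′)-ene, 5′α-H, 8′β-methyl) | CCCC[Sn](CCCC)(CCCC)CO[C@H]1CCC(C)(C)[C@@H]2C=C[C@H](C)C(C)=C12 | intermediate
28 | 6′,7′-dihydro derivative of 27 | CCCC[Sn](CCCC)(CCCC)CO[C@H]1CCC(C)(C)[C@@H]2CC[C@H](C)C(C)=C12 | intermediate
29 | alkoxymethyllithium from 28 | [Li]CO[C@H]1CCC(C)(C)[C@@H]2CC[C@H](C)C(C)=C12 | intermediate
30 | [(1R,2S,4aS)-1,2,5,5-tetramethyl-1,2,3,4,4a,5,6,7-octahydronaphthalen-1-yl]methanol | OC[C@@]1(C)C2=CCCC(C)(C)[C@@H]2CC[C@@H]1C | intermediate
31 | (1R,2S,4aS)-1-(iodomethyl)-1,2,5,5-tetramethyl-1,2,3,4,4a,5,6,7-octahydronaphthalene | IC[C@@]1(C)C2=CCCC(C)(C)[C@@H]2CC[C@@H]1C | intermediate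
32 | C12 organolithium from 31 | [Li]C[C@@]1(C)C2=CCCC(C)(C)[C@@H]2CC[C@@H]1C | intermediate
33 | lithium alkoxide of the coupled C11 carbinol (C11 epimers) | CC(C)(C)[Si](C)(C)O[C@@H]1CCC[C@H]2[C@]1(C(O[Li])C[C@@]1(C)C3=CCCC(C)(C)[C@@H]3CC[C@@H]1C)CC[C@H](C)[C@]2(C)Cc1cc(OC)ccc1OC | intermediate
34 | S-methyl xanthate of the C11 carbinol (C11 epimers) | CC(C)(C)[Si](C)(C)O[C@@H]1CCC[C@H]2[C@]1(C(OC(=S)SC)C[C@@]1(C)C3=CCCC(C)(C)[C@@H]3CC[C@@H]1C)CC[C@H](C)[C@]2(C)Cc1cc(OC)ccc1OC | intermediate
35 | coupled 4α-silyl ether with CH2–CH2 bridge | CC(C)(C)[Si](C)(C)O[C@@H]1CCC[C@H]2[C@]1(CC[C@@]1(C)C3=CCCC(C)(C)[C@@H]3CC[C@@H]1C)CC[C@H](C)[C@]2(C)Cc1cc(OC)ccc1OC | intermediate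
36 | coupled 4α-alcohol | O[C@@H]1CCC[C@H]2[C@]1(CC[C@@]1(C)C3=CCCC(C)(C)[C@@H]3CC[C@@H]1C)CC[C@H](C)[C@]2(C)Cc1cc(OC)ccc1OC | intermediate
37 | coupled C4 ketone | O=C1CCC[C@H]2[C@]1(CC[C@@]1(C)C3=CCCC(C)(C)[C@@H]3CC[C@@H]1C)CC[C@H](C)[C@]2(C)Cc1cc(OC)ccc1OC | intermediate
38 | 4-methylidene dimethyl ether | C=C1CCC[C@H]2[C@]1(CC[C@@]1(C)C3=CCCC(C)(C)[C@@H]3CC[C@@H]1C)CC[C@H](C)[C@]2(C)Cc1cc(OC)ccc1OC | intermediate
39 | benzoquinone | C=C1CCC[C@H]2[C@]1(CC[C@@]1(C)C3=CCCC(C)(C)[C@@H]3CC[C@@H]1C)CC[C@H](C)[C@]2(C)CC1=CC(=O)C=CC1=O | intermediate
40 | hydroquinone | C=C1CCC[C@H]2[C@]1(CC[C@@]1(C)C3=CCCC(C)(C)[C@@H]3CC[C@@H]1C)CC[C@H](C)[C@]2(C)Cc1cc(O)ccc1O | intermediate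
41 | CNP0439949.2, hydroquinone bis(hydrogen sulfate) | C=C1CCC[C@H]2[C@]1(CC[C@@]1(C)C3=CCCC(C)(C)[C@@H]3CC[C@@H]1C)CC[C@H](C)[C@]2(C)Cc1cc(OS(=O)(=O)O)ccc1OS(=O)(=O)O | target

## Step count and least certain steps

Total: 27 steps. Longest linear sequence: 17 steps (steps 1, 3–11 and 21–27, from 1); the right-half branch (steps 12–20, then 21–27) has 16.

**Step 3 (key step).** The six-membered β-keto ester chelate may give insufficient enantioface discrimination with this diene. The Lewis acid may also strip the silyl group, so that Michael addition occurs without ring closure, and 4 may dimerise before it is intercepted.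
Fallback, from 4 and 6 back to 8: the cycloaddition is run with an achiral promoter (ZnBr2, CH2Cl2, −40 °C), which gives 7 together with its mirror image, the antipodal adduct F1. The C4 ketone is then reduced with catecholborane and the 2-methyl-CBS oxazaborolidine instead of NaBH4, the catalyst enantiomer being chosen so that 7 gives 8. Under the same reagent control F1 gives the diastereomeric alcohol F2, which is removed by chromatography, and 8 re-enters at step 5. Asymmetric catalysis is thus replaced by a reagent-controlled resolution at the cost of half the material.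

**Step 17.** The ether stereocentre may control the diene face poorly, and the catalyst may be retarded by the hindered diene terminus next to the quaternary carbon.
Fallback, from 24 back to 27: the ynone 24, whose triple bond is activated by the C1′ carbonyl, is cyclised thermally (toluene, 110 °C) in an ordinary intramolecular Diels–Alder reaction to the racemic dienone F3. Reduction with catecholborane and the 2-methyl-CBS oxazaborolidine sets C1′ under reagent control and converts the two enantiomers into diastereomers. The isomer with 1′α-OH, 5′α-H and 8′β-methyl, dienol F4, is separated from the diastereomeric dienol F5 and O-alkylated (KH, Bu3SnCH2I) to 27.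

**Step 9.** Facial selectivity at C8 may be poor: if the ring B conformer with the C9 methyl pseudoaxial dominates, hydrogen arrives from the β face and the C8 epimer forms.
Fallback, from 13 back to 15, in which the C8 configuration is decided by attack at C6 and a suprafacial hydrogen shift instead of by the face of C8: CH3Li/CeCl3 adds to the C8 ketone of 13 to give the tertiary allylic alcohol F6. Oxidative 1,3-transposition with pyridinium chlorochromate (C5H5NH)[CrO3Cl] gives the 6-oxo-7-ene F7. Its tosylhydrazone F8 is reduced with catecholborane (then NaOAc, CHCl3, reflux); hydride adds to C6 from the convex β face, and the allylic diazene passes its hydrogen to C8 on the α face with loss of N2, giving the 6-ene F9. Hydrogenation of the C6=C7 bond (H2, Pd/C) gives 15.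

**Step 21 (with step 20).** Lithium–iodine exchange or the addition of a neopentyl nucleophile to a neopentyl aldehyde may be too slow, so that the organolithium is lost by protonation before it couples.
Fallback, from 31 and 17 back to 35, a Julia–Kocienski olefination: 31 is displaced by 1-phenyl-1H-tetrazole-5-thiol (K2CO3, DMF, 90 °C) to the tetrazolyl sulfide F10, and oxidation ((NH4)6Mo7O24, H2O2, EtOH) gives the sulfone F11. Its anion (KN(SiMe3)2, THF, −78 °C) condenses with 17 to the (E)-C11=C12 alkene F12. Diimide reduction of this disubstituted alkene, which leaves the trisubstituted C1′=C10′ bond alone, gives 35.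

## Further compounds

F1 | step 3 | antipode of adduct 7 | O=C1CCC[C@@H]2[C@@]1(C(=O)OC)CC=C(O[Si](C)(C)C(C)(C)C)[C@@H]2C
F2 | step 3 | diastereomeric C4 alcohol from F1 (C4 as in 8, other centres antipodal) | O[C@@H]1CCC[C@@H]2[C@@]1(C(=O)OC)CC=C(O[Si](C)(C)C(C)(C)C)[C@@H]2C
F3 | step 17 | racemic 4,4,8,9-tetramethyl bicyclic dienone (C1′ ketone, 9′(10′)-ene, 6′-ene; one enantiomer drawn) | CC1=C2C(=O)CCC(C)(C)[C@@H]2C=C[C@@H]1C
F4 | step 17 | dienol with 1′α-OH, 5′α-H, 8′β-methyl | O[C@H]1CCC(C)(C)[C@@H]2C=C[C@H](C)C(C)=C12
F5 | step 17 | diastereomeric dienol from the other enantiomer of F3 | O[C@H]1CCC(C)(C)[C@H]2C=C[C@@H](C)C(C)=C12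
F6 | step 9 | C8 tertiary allylic alcohol (8-methyl, 8-hydroxy, 6-ene; C8 epimers) | CC(C)(C)[Si](C)(C)O[C@@H]1CCC[C@H]2[C@]1(C(=O)OC)C=CC(C)(O)[C@]2(C)Cc1cc(OC)ccc1OC
F7 | step 9 | transposed enone (C6 ketone, C7=C8 bearing the C8 methyl) | CC(C)(C)[Si](C)(C)O[C@@H]1CCC[C@H]2[C@]1(C(=O)OC)C(=O)C=C(C)[C@]2(C)Cc1cc(OC)ccc1OC
F8 | step 9 | tosylhydrazone of F7 | CC(C)(C)[Si](C)(C)O[C@@H]1CCC[C@H]2[C@]1(C(=O)OC)C(=NNS(=O)(=O)c3ccc(C)cc3)C=C(C)[C@]2(C)Cc1cc(OC)ccc1OC
F9 | step 9 | 6-ene with 8β-methyl and 8α-H | CC(C)(C)[Si](C)(C)O[C@@H]1CCC[C@H]2[C@]1(C(=O)OC)C=C[C@H](C)[C@]2(C)Cc1cc(OC)ccc1OC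
F10 | step 21 | 1-phenyl-1H-tetrazol-5-yl sulfide of the right half | c1ccccc1-n1nnnc1SC[C@@]1(C)C2=CCCC(C)(C)[C@@H]2CC[C@@H]1C
F11 | step 21 | 1-phenyl-1H-tetrazol-5-yl sulfone of the right half | c1ccccc1-n1nnnc1S(=O)(=O)C[C@@]1(C)C2=CCCC(C)(C)[C@@H]2CC[C@@H]1C
F12 | step 21 | coupled E C11=C12 alkene (4α-OTBS) | CC(C)(C)[Si](C)(C)O[C@@H]1CCC[C@H]2[C@]1(/C=C/[C@@]1(C)C3=CCCC(C)(C)[C@@H]3CC[C@@H]1C)CC[C@H](C)[C@]2(C)Cc1cc(OC)ccc1OC
A1 | alternative 1 | methylenecyclobutane photoadduct | C=C1C[C@@]2(C)[C@@]13C(=O)CCC(C)(C)[C@@H]3CC[C@@H]2C
A2 | alternative 1 | C1′-keto 9′(10′)-ene octalin | CC1=C2C(=O)CCC(C)(C)[C@@H]2CC[C@@H]1C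
A3 | alternative 1 | propa-1,2-diene | C=C=C
A4 | alternative 2 | 2-(2,5-dimethoxybenzyl)-2,3-dimethylcyclohexan-1-one | O=C1CCC[C@H](C)[C@]1(C)Cc1cc(OC)ccc1OC
A5 | alternative 2 | 2-(2,5-dimethoxybenzyl)cyclohex-2-en-1-one | O=C1CCCC=C1Cc1cc(OC)ccc1OC
A6 | alternative 3 | hydroquinone monomethyl ether of the target skeleton | C=C1CCC[C@H]2[C@]1(CC[C@@]1(C)C3=CCCC(C)(C)[C@@H]3CC[C@@H]1C)CC[C@H](C)[C@]2(C)Cc1cc(OC)ccc1O
A7 | alternative 3 | pentacarbonyl[methoxy(vinyl)carbene]chromium (CO)5Cr=C(OCH3)CH=CH2 | COC(C=C)=[Cr](=C=O)(=C=O)(=C=O)(=C=O)=C=O
A8 | alternative 3 | C9-propargyl analogue of the target skeleton | C=C1CCC[C@H]2[C@]1(CC[C@@]1(C)C3=CCCC(C)(C)[C@@H]3CC[C@@H]1C)CC[C@H](C)[C@]2(C)CC#C
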